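**Plan**

Locants are those of the azulene skeleton of the target (C3 carbinol, C3a/C8a ring fusion, C4 ester carbon, C6 formyl-bearing carbon).
Retrosynthesis: first the C4–O aroyl ester and the C6 CHO (from CO2Me); then the seven-membered ring at C5–C6 and C8–C8a, i.e. a C6–C7–C8 vinylcarbene (methyl 2-diazobut-3-enoate) plus the 2-siloxy diene C5=C4(OSi)–C3a=C8a; then the cyclopentene at C3–iPr and C3a–C4, back to 2-bromo-3-methylcyclopent-2-enone.
Forward: the cyclopentene with its C3 carbinol is made first; the seven-membered ring is closed last by Rh-catalysed cyclopropanation/divinylcyclopropane Cope rearrangement (formal (4+3)); C3a, C4 and the oxidation levels are then adjusted and the ester is attached.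
Enabling feature: in the seven-membered ring the C6=C7 alkene that carries the carbonyl carbon lies 1,4 to the C3a–C4(O) unit, with sp3 C5 and C8 between them; this is the cyclohepta-1,4-diene (enoate plus enol ether) that a vinylcarbene and a 2-oxy-1,3-diene deliver, with quaternary C8a as the substituted diene terminus.
Stereochemistry: C3 from a catalytic asymmetric isopropyl addition; C8a from the chiral Rh catalyst (cyclopropane configuration relayed by the boat Cope transition state); C3a by protonation anti to OSiEt3/CH3; C4 by dissolving-metal (thermodynamic) reduction.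

Key step: step 5

Remark: the sense of induction of the two chiral catalysts (steps 1 and 5) is assigned by analogy with their usual models; both are available in either enantiomeric form, so the assignment can be corrected without changing the route.

**Route**

Step 1
Reactants: 1 2-bromo-3-methylcyclopent-2-en-1-one
Product: 2 (1R)-2-bromo-3-methyl-1-(propan-2-yl)cyclopent-2-en-1-ol
Conditions: iPr2Zn (2.5 equiv), Ti(OiPr)4 (1.2 equiv), trans-1,2-bis(hydroxycamphorsulfonamido)cyclohexane ligand (10 mol %), PhMe, 0 °C → rt; sat. aq NH4Cl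
Reagents that add atoms: diisopropylzinc CC(C)[Zn]C(C)C
Why: Titanium/bis(sulfonamide) diol-catalysed enantioselective 1,2-addition of a dialkylzinc to an α-substituted cyclic enone, here with a secondary alkyl group: the 2-bromo substituent makes the two flanks of the carbonyl strongly different for the chiral titanium complex, which delivers isopropyl to one face and sets C3 (1R in 2), while the β-methyl group and the bromine block conjugate addition.

Step 2
Reactants: 2 (1R)-2-bromo-3-methyl-1-(propan-2-yl)cyclopent-2-en-1-ol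
Product: 4 1-[(5R)-5-hydroxy-2-methyl-5-(propan-2-yl)cyclopent-1-en-1-yl]ethan-1-one, via ethoxy diene 3 (not isolated)
Conditions: tributyl(1-ethoxyvinyl)stannane (1.5 equiv), Pd(PPh3)4 (5 mol %), CuI (10 mol %), PhMe, 100 °C; then 1 M aq HCl, THF, 0 °C
Reagents that add atoms: tributyl(1-ethoxyvinyl)stannane CCCC[Sn](CCCC)(CCCC)C(=C)OCC; water O
Why: Stille coupling of the hindered vinyl bromide with an acetyl-anion equivalent (copper co-catalysis for the slow transmetalation), then mild acid hydrolysis of enol ether 3 to the methyl ketone; the C3 stereocentre is not involved and the acyl group on the adjacent alkene disfavours ionisation of the tertiary allylic alcohol.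

Step 3
Reactants: 4 1-[(5R)-5-hydroxy-2-methyl-5-(propan-2-yl)cyclopent-1-en-1-yl]ethan-1-one
Product: 5 triethyl[(1-{(5R)-2-methyl-5-(propan-2-yl)-5-[(triethylsilyl)oxy]cyclopent-1-en-1-yl}ethenyl)oxy]silane
Conditions: TESOTf (2.6 equiv), Et3N (4 equiv), CH2Cl2, −78 → 0 °C
Reagents that add atoms: triethylsilyl trifluoromethanesulfonate CC[Si](CC)(CC)OS(=O)(=O)C(F)(F)F
Why: Silyl triflate/amine silylation: the tertiary hydroxyl is capped (against O–H insertion in step 5) and the methyl ketone is enol-silylated on its methyl side, the only α-position with hydrogen, by the usual kinetic preference for α′- over γ-deprotonation, giving the cross-conjugated 2-siloxy-1,3-diene.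

Step 4
Reactants: 6 methyl but-3-enoate
Product: 7 methyl 2-diazobut-3-enoate
Conditions: p-ABSA (1.2 equiv), DBU (1.3 equiv), MeCN, 0 °C; pentane extraction, solution used at once
Reagents that add atoms: 4-acetamidobenzenesulfonyl azide CC(=O)Nc1ccc(cc1)S(=O)(=O)N=[N+]=[N-]
Why: Regitz diazo transfer (sulfonyl azide, amidine base) to the α-carbon of the β,γ-unsaturated ester, which is activated by both the ester and the vinyl group; the volatile, thermally labile vinyldiazoacetate is kept cold in pentane and used at once.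

Step 5
Reactants: 5 triethyl[(1-{(5R)-2-methyl-5-(propan-2-yl)-5-[(triethylsilyl)oxy]cyclopent-1-en-1-yl}ethenyl)oxy]silane; 7 methyl 2-diazobut-3-enoate
Product: 9 methyl (3R,8aR)-8a-methyl-3-(propan-2-yl)-3,4-bis(triethylsilyloxy)-1,2,3,5,8,8a-hexahydroazulene-6-carboxylate, via divinylcyclopropane 8 (not isolated)
Conditions: Rh2(S-DOSP)4 (1 mol %), 7 (3 equiv, slow addition), hexanes, −40 °C → rt; then PhMe, 80 °C
Reagents that add atoms: none
Why: Rh2(S-DOSP)4 converts 7 into a donor/acceptor vinylcarbenoid that cyclopropanates the terminal enol-ether alkene of 5 (C4=C5; the ring alkene is tetrasubstituted and inert) to the cis-divinylcyclopropane 8, whose [3,3] shift through the geometrically enforced boat transition state breaks C4–C6 and forms C8–C8a. This is the tandem cyclopropanation/Cope rearrangement (formal (4+3) cycloaddition) of vinyldiazoacetates with 2-oxygenated and terminally disubstituted 1,3-dienes, the closest known reaction type. The seven-membered ring is closed onto the preformed cyclopentene by an intermolecular (4+3) annulation, C5–C6 arising by carbene transfer and C8–C8a by the sigmatropic step, and it emerges as the cyclohepta-1,4-diene with the C6 ester, the C6=C7 alkene and the C4 enol ether in their final positions. The one new stereocentre that persists, quaternary C8a, is fixed by the (1S,2R) configuration of 8, because in the boat transition state the C6 vinyl group can reach only the face of C3a=C8a anti to the C3 silyloxy group, and that cyclopropane configuration is imposed by the chiral catalyst at the prochiral enol ether (reagent control, remote from C3). The step needs site selectivity (the electron-rich 1,1-disubstituted enol ether against the hindered ring alkene), cis-divinyl geometry (alkenyl group cis to the vinyl donor, with thermal equilibration of the donor–acceptor cyclopropane as reserve) and diastereoface selectivity at C8a (catalyst-controlled; products from the minor enantiomer of 5 or from mismatched cyclopropanation are diastereomers and are separated). Hydrocarbon solvent and the prolinate catalyst suppress attack at the vinylogous carbene position, the silyl ether excludes O–H insertion, and the final heating overcomes the retardation of the Cope step by the Z-methyl group on C8a.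

Step 6
Reactants: 9 methyl (3R,8aR)-8a-methyl-3-(propan-2-yl)-3,4-bis(triethylsilyloxy)-1,2,3,5,8,8a-hexahydroazulene-6-carboxylate
Product: 10 [(3R,8aR)-8a-methyl-3-(propan-2-yl)-3,4-bis(triethylsilyloxy)-1,2,3,5,8,8a-hexahydroazulen-6-yl]methanol
Conditions: DIBAL-H (2.5 equiv), CH2Cl2, −78 °C; Rochelle salt work-up
Reagents that add atoms: none
Why: DIBAL-H 1,2-reduction of the α,β-unsaturated methyl ester to the allylic alcohol at −78 °C; both silyl ethers, including the enol ether that masks the C4 ketone, are inert to the hydride, so the ketone is not touched at this stage.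

Step 7
Reactants: 10 [(3R,8aR)-8a-methyl-3-(propan-2-yl)-3,4-bis(triethylsilyloxy)-1,2,3,5,8,8a-hexahydroazulen-6-yl]methanol
Product: 11 (3R,3aR,8aR)-3-hydroxy-6-(hydroxymethyl)-8a-methyl-3-(propan-2-yl)-2,3,3a,5,8,8a-hexahydroazulen-4(1H)-one
Conditions: TBAF (2.5 equiv), AcOH (3 equiv), THF, −20 °C → rt
Reagents that add atoms: none
Why: Fluoride desilylation: the enol ether is cleaved first and acetic acid protonates the C3a=C4 enolate on the face opposite the C3 silyloxy group and the angular methyl group, setting C3a (H trans to CH3, trans ring fusion, also the isomer with C4 trans to isopropyl), and the tertiary silyl ether is removed on warming, the buffer suppressing retro-aldol cleavage and dehydration of the tertiary aldol.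

Step 8
Reactants: 11 (3R,3aR,8aR)-3-hydroxy-6-(hydroxymethyl)-8a-methyl-3-(propan-2-yl)-2,3,3a,5,8,8a-hexahydroazulen-4(1H)-one
Product: 12 (3R,3aS,4S,8aR)-6-(hydroxymethyl)-8a-methyl-3-(propan-2-yl)-1,2,3,3a,4,5,8,8a-octahydroazulene-3,4-diol
Conditions: Li, NH3(l)/THF, t-BuOH, −78 °C; NH4Cl
Reagents that add atoms: none
Why: Dissolving-metal reduction of the ketone: the C4 carbanion/ketyl is protonated to give the thermodynamically preferred alcohol, with the C4–O bond equatorial, anti to the C3a–C8a bond and trans to the angular methyl group (4S), whereas hydride reagents would add anti to that 1,3-related methyl group and give the axial epimer; the isolated alkene and the two alkoxides are inert.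

Step 9
Reactants: 12 (3R,3aS,4S,8aR)-6-(hydroxymethyl)-8a-methyl-3-(propan-2-yl)-1,2,3,3a,4,5,8,8a-octahydroazulene-3,4-diol
Product: 13 (3R,3aS,4S,8aR)-3,4-dihydroxy-8a-methyl-3-(propan-2-yl)-1,2,3,3a,4,5,8,8a-octahydroazulene-6-carbaldehyde
Conditions: MnO2 (20 equiv), CH2Cl2, rt
Reagents that add atoms: none
Why: Chemoselective allylic oxidation with manganese dioxide converts only the primary allylic alcohol into the enal; the saturated secondary C4–OH and the tertiary C3–OH do not react.

Step 10
Reactants: 13 (3R,3aS,4S,8aR)-3,4-dihydroxy-8a-methyl-3-(propan-2-yl)-1,2,3,3a,4,5,8,8a-octahydroazulene-6-carbaldehyde; 14 4-[(tert-butyldimethylsilyl)oxy]benzoic acid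
Product: 15 (3R,3aS,4S,8aR)-6-formyl-3-hydroxy-8a-methyl-3-(propan-2-yl)-1,2,3,3a,4,5,8,8a-octahydroazulen-4-yl 4-[(tert-butyldimethylsilyl)oxy]benzoate
Conditions: EDC·HCl (2 equiv), DMAP (1 equiv), CH2Cl2, rt
Reagents that add atoms: none
Why: Steglich esterification (carbodiimide/DMAP) acylates the equatorial secondary C4–OH with retention; the tertiary C3–OH is too hindered to compete and the phenol is masked as its silyl ether.

Step 11
Reactants: 15 (3R,3aS,4S,8aR)-6-formyl-3-hydroxy-8a-methyl-3-(propan-2-yl)-1,2,3,3a,4,5,8,8a-octahydroazulen-4-yl 4-[(tert-butyldimethylsilyl)oxy]benzoate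
Product: 16 (3R,3aS,4S,8aR)-6-formyl-3-hydroxy-8a-methyl-3-(propan-2-yl)-1,2,3,3a,4,5,8,8a-octahydroazulen-4-yl 4-hydroxybenzoate
Conditions: TBAF (1.1 equiv), AcOH (1.5 equiv), THF, 0 °C
Reagents that add atoms: none
Why: Buffered fluoride cleaves the aryl silyl ether, by far the most labile group present, without touching the benzoate, the enal or the tertiary alcohol (desilylation).

**Compound list**

1 | 2-bromo-3-methylcyclopent-2-en-1-one | CC1=C(Br)C(=O)CC1 | starting material
2 | (1R)-2-bromo-3-methyl-1-(propan-2-yl)cyclopent-2-en-1-ol | CC(C)[C@]1(O)CCC(C)=C1Br | intermediate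
3 | (1R)-2-(1-ethoxyethenyl)-3-methyl-1-(propan-2-yl)cyclopent-2-en-1-ol | CC(C)[C@]1(O)CCC(C)=C1C(=C)OCC | intermediate
4 | 1-[(5R)-5-hydroxy-2-methyl-5-(propan-2-yl)cyclopent-1-en-1-yl]ethan-1-one | CC(C)[C@]1(O)CCC(C)=C1C(C)=O | intermediate
5 | triethyl[(1-{(5R)-2-methyl-5-(propan-2-yl)-5-[(triethylsilyl)oxy]cyclopent-1-en-1-yl}ethenyl)oxy]silane | CC(C)[C@]1(O[Si](CC)(CC)CC)CCC(C)=C1C(=C)O[Si](CC)(CC)CC | intermediate
6 | methyl but-3-enoate | C=CCC(=O)OC | starting material
7 | methyl 2-diazobut-3-enoate | C=CC(=[N+]=[N-])C(=O)OC | intermediate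
8 | methyl (1S,2R)-1-ethenyl-2-{(5R)-2-methyl-5-(propan-2-yl)-5-[(triethylsilyl)oxy]cyclopent-1-en-1-yl}-2-[(triethylsilyl)oxy]cyclopropane-1-carboxylate | CC(C)[C@]1(O[Si](CC)(CC)CC)CCC(C)=C1[C@]2(O[Si](CC)(CC)CC)C[C@@]2(C=C)C(=O)OC | intermediate
9 | methyl (3R,8aR)-8a-methyl-3-(propan-2-yl)-3,4-bis(triethylsilyloxy)-1,2,3,5,8,8a-hexahydroazulene-6-carboxylate | CC(C)[C@]1(O[Si](CC)(CC)CC)CC[C@]2(C)CC=C(C(=O)OC)CC(O[Si](CC)(CC)CC)=C12 | intermediate
10 | [(3R,8aR)-8a-methyl-3-(propan-2-yl)-3,4-bis(triethylsilyloxy)-1,2,3,5,8,8a-hexahydroazulen-6-yl]methanol | CC(C)[C@]1(O[Si](CC)(CC)CC)CC[C@]2(C)CC=C(CO)CC(O[Si](CC)(CC)CC)=C12 | intermediate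
11 | (3R,3aR,8aR)-3-hydroxy-6-(hydroxymethyl)-8a-methyl-3-(propan-2-yl)-2,3,3a,5,8,8a-hexahydroazulen-4(1H)-one | CC(C)[C@]1(O)CC[C@]2(C)CC=C(CO)CC(=O)[C@H]21 | intermediate
12 | (3R,3aS,4S,8aR)-6-(hydroxymethyl)-8a-methyl-3-(propan-2-yl)-1,2,3,3a,4,5,8,8a-octahydroazulene-3,4-diol | CC(C)[C@]1(O)CC[C@]2(C)CC=C(CO)C[C@H](O)[C@H]21 | intermediate
13 | (3R,3aS,4S,8aR)-3,4-dihydroxy-8a-methyl-3-(propan-2-yl)-1,2,3,3a,4,5,8,8a-octahydroazulene-6-carbaldehyde | CC(C)[C@]1(O)CC[C@]2(C)CC=C(C=O)C[C@H](O)[C@H]21 | intermediate
14 | 4-[(tert-butyldimethylsilyl)oxy]benzoic acid | CC(C)(C)[Si](C)(C)Oc1ccc(cc1)C(=O)O | starting material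
15 | (3R,3aS,4S,8aR)-6-formyl-3-hydroxy-8a-methyl-3-(propan-2-yl)-1,2,3,3a,4,5,8,8a-octahydroazulen-4-yl 4-[(tert-butyldimethylsilyl)oxy]benzoate | CC(C)[C@]1(O)CC[C@]2(C)CC=C(C=O)C[C@H](OC(=O)c3ccc(O[Si](C)(C)C(C)(C)C)cc3)[C@H]21 | intermediate
16 | (3R,3aS,4S,8aR)-6-formyl-3-hydroxy-8a-methyl-3-(propan-2-yl)-1,2,3,3a,4,5,8,8a-octahydroazulen-4-yl 4-hydroxybenzoate | CC(C)[C@]1(O)CC[C@]2(C)CC=C(C=O)C[C@H](OC(=O)c3ccc(O)cc3)[C@H]21 | target

**Count and risks**

Total steps: 11. Longest linear sequence: 10 steps (steps 1–3 and 5–11).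

Step 5 (key step). What may go wrong: loss of diastereoface control at C8a (mismatched substrate/catalyst pairing, or scrambling through zwitterionic opening of the donor–acceptor cyclopropane), trapping at the vinylogous carbene position, or a Cope step that stalls at the cyclopropane. Fallback, closing the ring by olefin metathesis, from 4 back to 11: 4 is silylated (TESOTf, 2,6-lutidine) to 1-{(5R)-2-methyl-5-(propan-2-yl)-5-[(triethylsilyl)oxy]cyclopent-1-en-1-yl}ethan-1-one F1. Copper-mediated conjugate allylation (allylMgBr, CuBr·SMe2, TMSCl, THF, −78 °C; aq. acid), anti to the silyloxy group, with protonation at C3a, should give the 2-allyl-2-methylcyclopentyl methyl ketone F2 (allyl trans to OSiEt3, acetyl cis to it). Pd-catalysed α-alkenylation of its methyl-side enolate (LiHMDS; 2-bromoallyl TBS ether, Pd/t-Bu3P) gives the 1,7-diene ketone F3. Ring-closing metathesis (second-generation Ru carbene, CH2Cl2, 40 °C) forms C6=C7 and gives the 3-O-triethylsilyl, 6-CH2O-TBS ether of 11 F4, and TBAF/AcOH then returns 11.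

Step 1. What may go wrong: transfer of a β-hydrogen from the isopropyl–metal species (reduction of the ketone) instead of the isopropyl group, or weak facial discrimination. Fallback from 1 back to 2: addition of the organocerium reagent from iPrMgCl and CeCl3 (THF, −78 °C) gives racemic 2-bromo-3-methyl-1-(propan-2-yl)cyclopent-2-en-1-ol F5, which is resolved by preparative chromatography on a chiral stationary phase; the 1R enantiomer is 2.

Step 8. What may go wrong: protonation of the C4 carbanion from the wrong side, pinacol coupling, or retro-aldol cleavage of the β-alkoxy ketone under the basic conditions. Fallback from 11 back to 12: reduction with NaBH4/CeCl3 (MeOH, −40 °C), which should add hydride anti to the angular methyl group, gives the axial epimer (3R,3aS,4R,8aR)-6-(hydroxymethyl)-8a-methyl-3-(propan-2-yl)-1,2,3,3a,4,5,8,8a-octahydroazulene-3,4-diol F6. This is epimerised at C4 to 12 by Meerwein–Ponndorf–Verley/Oppenauer equilibration (Al(OiPr)3, catalytic acetone, iPrOH/PhMe, 80 °C).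

**Further compounds**

F1 | step 5 | 1-{(5R)-2-methyl-5-(propan-2-yl)-5-[(triethylsilyl)oxy]cyclopent-1-en-1-yl}ethan-1-one | CC(C)[C@]1(O[Si](CC)(CC)CC)CCC(C)=C1C(C)=O
F2 | step 5 | 1-{2-allyl-2-methyl-5-(propan-2-yl)-5-[(triethylsilyl)oxy]cyclopentyl}ethan-1-one (allyl trans to OSiEt3, acetyl cis to OSiEt3) | CC(C)[C@]1(O[Si](CC)(CC)CC)CC[C@](C)(CC=C)[C@H]1C(C)=O
F3 | step 5 | 1-{2-allyl-2-methyl-5-(propan-2-yl)-5-[(triethylsilyl)oxy]cyclopentyl}-3-{[(tert-butyldimethylsilyl)oxy]methyl}but-3-en-1-one (ring configuration as F2) | CC(C)[C@]1(O[Si](CC)(CC)CC)CC[C@](C)(CC=C)[C@H]1C(=O)CC(=C)CO[Si](C)(C)C(C)(C)C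
F4 | step 5 | (3R,3aR,8aR)-6-{[(tert-butyldimethylsilyl)oxy]methyl}-8a-methyl-3-(propan-2-yl)-3-[(triethylsilyl)oxy]-2,3,3a,5,8,8a-hexahydroazulen-4(1H)-one | CC(C)[C@]1(O[Si](CC)(CC)CC)CC[C@]2(C)CC=C(CO[Si](C)(C)C(C)(C)C)CC(=O)[C@H]21
F5 | step 1 | racemic 2-bromo-3-methyl-1-(propan-2-yl)cyclopent-2-en-1-ol | CC(C)C1(O)CCC(C)=C1Br
F6 | step 8 | (3R,3aS,4R,8aR)-6-(hydroxymethyl)-8a-methyl-3-(propan-2-yl)-1,2,3,3a,4,5,8,8a-octahydroazulene-3,4-diol | CC(C)[C@]1(O)CC[C@]2(C)CC=C(CO)C[C@@H](O)[C@H]21
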